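The constants come from no measurement; no experiment stands behind them.

In a one-step world a feed much longer than the step's own time is a safe feed: each portion of reagent is used about as it arrives, and the yield follows the dosing curve. Four flasks run an exchange that can go past the wanted complex with one exchanged, which also crystallises.

    starting complex + incoming ligand ⇌ leaving ligand + complex with one exchanged (K1 = 8.30, k1 = 3.47 M⁻¹ min⁻¹, Ea1 = 71.0 kJ mol⁻¹, ΔH1 = −27.0 kJ mol⁻¹)
    complex with one exchanged + incoming ligand ⇌ leaving ligand + complex with two exchanged (K2 = 2.2, k2 = 1.00 M⁻¹ min⁻¹, Ea2 = 53.0 kJ mol⁻¹, ΔH2 = −35.0 kJ mol⁻¹)
    complex with two exchanged + incoming ligand ⇌ leaving ligand + complex with three exchanged (K3 = 2.32, k3 = 1.24 M⁻¹ min⁻¹, Ea3 = 62.0 kJ mol⁻¹, ΔH3 = −25.0 kJ mol⁻¹)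
    complex with three exchanged + incoming ligand ⇌ leaving ligand + complex with four exchanged (K4 = 3.71, k4 = 4.89 M⁻¹ min⁻¹, Ea4 = 66.0 kJ mol⁻¹, ΔH4 = −11.0 kJ mol⁻¹)
    crystals ⇌ complex with one exchanged, rate k5*(cs5 - [complex with one exchanged]) while solid is left; crystals form when [complex with one exchanged] > cs5 (cs5 = 1.3 mM, k5 = 9.07 min⁻¹)
    (constants at 35 °C)

| flask | starting complex | incoming ligand | leaving ligand | time | remark | temperature |
|---|---|---|---|---|---|---|
| south | 18 mM | 1.05 equiv (fed, over 2.0 h) | 2.00 equiv | 2.5 h | the addition at 5 °C, then warmed to 35 °C; the feed brings no volume worth counting |  |
| south-east | 18 mM | 1.05 equiv (fed, over 2.0 h) | 2.00 equiv | 2.5 h | all else is in the flask from the start; the feed brings no volume worth counting | 35 °C |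
| north-east | 18 mM (fed, over 2.0 h) | 1.05 equiv | 2.00 equiv | 2.5 h | all else is in the flask from the start; the feed brings no volume worth counting | 35 °C |
| south-west | 18 mM | 1.05 equiv | 2.00 equiv | 2.5 h | everything together at the start at 5 °C, warmed to 35 °C at 2.0 h |  |

- the flask that comes out highest in amount of complex with one exchanged, in percent of the starting complex charged, or "all alike" when all lie within 1.5 percentage points (south / south-east / north-east / south-west / all alike)
- complex with one exchanged at the end, in percent of the starting complex charged, south
- complex with one exchanged at the end, in percent of the starting complex charged, south-east
- complex with one exchanged at the end, in percent of the starting complex charged, north-east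
- complex with one exchanged at the end, in percent of the starting complex charged, south-west

- complex with one exchanged is meant together with its crystals
- solid, in amounts per volume of the solution: crystals
- all constants are for 35 °C and move with temperature by the activation energies and enthalpies

Let τ, the second-order time of the first step, be one over its rate constant times the charged concentration of starting complex: 16.0 min at 35 °C. The feed in south-east lasts 7.50 such times, so it is longer than τ, and the bench rule promises that conversion tracks the feed.

The rule has a border. With a fraction f of starting complex left, incoming ligand needs about τ/f to find a partner, while the feed needs f·tf/eqX, with tf the feed time and eqX the equivalents, to supply enough ligand for that remainder. The two times meet at f = √(eqX·τ/tf), or 37.4%. Below that level in south-east, incoming ligand is reckoned to accumulate, and the rule stops working.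

The reckoning for south-east takes f as the level at the end of the feed, leaves out the reverse step, and lets plain second-order decay, in which 1/f grows by t/τ, run through the remaining 0.500 h. That reckons 22.0% of the starting complex left at the end.

Over-exchange is reckoned separately. Once crystals stand, dissolved complex with one exchanged is taken to sit near 1.3 mM, far below the charge of 18 mM. The second step's forward rate is then 2.08% of the first step's at charged amounts, the inverse of a selectivity factor. So south-east is reckoned at 76.4%.

North-east feeds starting complex into the full charge of incoming ligand, and its starting complex is taken to stand near f through the feed, where in south-east it is reckoned to fall to f only at the end. Taken at level f, the share of the second step rises to 5.56%, which gives 73.7%.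

For south and south-west, the cold 2.0 h is counted as if no step ran, so the whole charge is reckoned to decay through the tail to 34.8%. That gives 63.8% for south and 63.8% for south-west. The highest flask by this reckoning is south-east.

The forecast, whose figures differ from these, gives 62% for south, 78% for south-east, 74% for north-east and 63% for south-west, names south-east as highest, and holds that the cold flasks “waste the first two hours”.

The simulation gives 64.5% in south, 76.7% in south-east, 72.9% in north-east and 65.9% in south-west, with south-east highest.

In south-east, starting complex stands at 30.8% at the end of the feed, and τ carried through the 0.500 h from there gives 19.5% against the 21.6% present at 2.50 h, when its forward half-life of 0.75 h is shorter than the 2.6 h of dissolved complex with one exchanged in the second step. In south, the same τ laid over the same tail from the 84.0% present at warming gives 32.6% against 33.5% at the end.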